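At early times nothing moves: Tuesday's run still reads 99% starting material at 15.0 h. I take that as the lag, 15.0 h, the inhibition period in which the radical scavenger takes up the radicals from the initiator.

in all of them: starting material 0.51 M; initiator 0.96 mol%; radical scavenger 0.5 mol%
- Saturday's: coupling partner 1.5 equiv; scavenger 0.80 equiv; the very flask that is asked about, followed so far
- Tuesday's: coupling partner 1.5 equiv; scavenger 0.54 equiv; run made earlier
- flask: coupling partner 1.50 equiv; scavenger 0.800 equiv; time 2.0 d

| run | time / h | starting material / % | product / % |
|---|---|---|---|
| Saturday's | 1.50 | 98 | 0 |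
| Saturday's | 5.00 | 103 | 1 |
| Saturday's | 8.00 | 101 | 0 |
| Saturday's | 12.0 | 101 | 1 |
| Saturday's | 20.0 | 73 | 22 |
| Saturday's | 25.0 | 61 | 41 |
| Tuesday's | 3.00 | 102 | 0 |
| Tuesday's | 10.0 | 102 | 1 |
| Tuesday's | 15.0 | 99 | 0 |
| Tuesday's | 25.0 | 61 | 40 |
| Tuesday's | 40.0 | 44 | 56 |
| Tuesday's | 50.0 | 34 | 63 |

(readings scatter by 2 percentage points)

1. part of the starting material that has reacted at 2.0 d
2. share of the unused coupling partner that is free and not bound as idle adduct, at 2.0 d

- the earlier runs do not show how much of coupling partner is bound; that part of a forecast is a guess

Tuesday's radical scavenger charge over that lag measures the radical supply, 3.33 × 10⁻⁴ h⁻¹ as a fraction of the charge. Tuesday's last reading, taken as first-order past the lag, gives a turnover constant of 0.0308 h⁻¹. Dividing this constant by the supply cancels the hours and leaves the kinetic chain length ν, 92.5.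

The forecast stands on the steep early stretch, where Saturday's readings give me 0.0494 h⁻¹, a chain length of 148. It holds that the scavenger preserves this pace: “Saturday's 0.80 equiv should hold out until about 80% conversion”. It says 76% (68% to 82%) reacted and 95% free.

I disagree, because Tuesday's constant already reads 0.0218 h⁻¹, lower than the early one, on the stretch that ends as conversion reaches about the 0.54 equiv of scavenger. With ν as it stands, my reckoning for this flask is 63.8% reacted.

The flask gives 62.8% reacted and 99.9% free. Taken as one first-order average past my lag and on my supply, that is a chain length of 89.8, a figure for the whole bending course and not a value at any moment.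

    initiator → 2 initiating radical (k = 0.0180 h⁻¹)
    starting material + initiating radical → capped initiator + first chain carrier (k = 25000 M⁻¹ s⁻¹)
    coupling partner + first chain carrier ⇌ product + second chain carrier (K = 0.180, k = 7.20 × 10⁶ M⁻¹ h⁻¹)
    starting material + second chain carrier → released group + first chain carrier (k = 5.90 × 10⁶ M⁻¹ h⁻¹)
    2 first chain carrier → ended chains A (k = 8.80 × 10⁷ M⁻¹ s⁻¹)
    2 second chain carrier → ended chains B (k = 5.00 × 10⁶ M⁻¹ s⁻¹)
    coupling partner + released group ⇌ idle adduct, settled at all times (K = 1.00 M⁻¹)
    scavenger + released group → scavenged by-product (k = 40.0 M⁻¹ h⁻¹)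
    first chain carrier + radical scavenger → ended chains C (k = 2.10 × 10⁶ M⁻¹ s⁻¹)

The steep early view has its region in the first day: the constant I read from Saturday's readings gives 64.1% starting material at 1.00 d, and the flask holds 64.1%. At 2.00 d, starting material has a half-life of 1.9 d by the step with second chain carrier, shorter than the 74 d by capture of initiating radical. The flask still holds 23.2% of its scavenger.

For the flask with 0.58 mol% of initiator, I take the lag to stretch to 24.8 h, the supply to shrink in proportion, and ν to grow as the inverse root of the loading, as for chains ending in pairs, to 119. That reckons to 42.6% reacted, and the computed flask gives 43.4%.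

All runs are simulated for substances that don't exist; the scatter is artificial.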